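Atom labels follow labdane numbering: ring A is C1–C5 with C10, ring B is C5–C10, C17 is the carboxyl carbon on C8, C18 and C19 are the methyl groups on C4, C20 is the methyl group on C10, and the side chain is C11–C15 with C16 on C13.

## Analysis of the target

The target 24 is a labdane-type diterpenoid acid built on a trans-fused decalin. Ring A carries a gem-dimethyl group on C4 and shares the quaternary, methyl-bearing C10 with ring B. Ring B carries an acetoxy group on C6, a C7=C8 double bond conjugated with the C17 carboxyl group, and on C9 a chain that ends in an (E)-3-methylpenta-2,4-dienyl unit. There are four stereocentres (5R, 6S, 9S, 10S). C20, the C9 side chain and the C6 acetate lie on one face of ring B and H-5 on the other, so the C9 chain is equatorial and the C6 oxygen is pseudo-axial, syn to C20 and to the axial methyl on C4. With ring A drawn on the left the angular methyl points down, which places the compound in the enantio series of the labdanes. The conjugated diene is sensitive to acid, electrophiles and metal hydrides; the allylic acetate γ to the carboxyl group can ionise or eliminate; the free acid limits the choice of late reagents. The hard points are the absolute configuration of the all-carbon quaternary C10, the hindered axial C6 oxygen, the trisubstituted C7=C8 alkene that carries C17, and the E geometry at C12=C13. The strategy rests on one mapping: C8, C9 and C10 with C20 correspond to the carbonyl carbon, the α-carbon and the methyl-bearing β-carbon of 3-methylcyclohex-2-en-1-one 3. The two bonds that leave ring B at C10 and C9 can therefore be made by 1,4-addition and enolate alkylation around that one enone.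

## Retrosynthetic reasoning

**End game, 24 back to 21.** The acid is traced to aldehyde 23, the acetate to alcohol 22, and the aldehyde to the primary allylic alcohol of diol 21. These are changes of oxidation level and acylation only. They are placed last because the diene must be installed with a metal hydride, which neither an ester nor an aldehyde tolerates. The forward steps must distinguish a primary from a hindered secondary allylic alcohol and must spare the diene.

**C13–C14, 21 back to 18 and 19.** The diene is cut between C13 and C14 into a C13 alkenyl metal and vinyl bromide 19, and the alkenyl metal is traced to the but-2-ynyl group of diol 18. An olefination at C12=C13 would have to control the geometry of a trisubstituted alkene; syn hydrometalation of an alkyne defines it by mechanism. The alkyne is also inert to the acid, base and organolithium used earlier, which a diene is not. The forward step must place the metal on C13 and not on C12.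

**C6–O, 18 back to 16 through 17.** The C6 oxygen and the C7=C8 alkene are traced to a C8 tertiary allylic alcohol with a C6=C7 alkene (16) by a 1,3-transposition; 17 is the 4-methoxybenzyl ether of 18. Because the shift in a six-membered ring is suprafacial, the C6 configuration becomes a question of the face on which the C8 oxygen sits. The forward reaction must move the oxygen without ionisation to a free allyl cation.

**C8–C17, 16 back to 10 and 14.** C17 is cut from C8, giving decalenone 10 and a protected hydroxymethyl anion derived from stannane 14. The cut is made here because the C8 carbonyl is already present and because the axial C20 methyl shields one face of C8, so the carbon nucleophile enters on the other face and the oxygen is left syn to C20.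

**C4–C5, 10 back to 9.** Ring A is opened between C4 and C5, giving monocyclic enone 9 with a 4-methylpent-3-enyl chain on C10. C4 is tertiary and can only be an electrophile (a cation from the C3=C4 alkene). C5 becomes a nucleophile through the C6=C7–C8=O enone as the γ-carbon of its dienol. The same carbonyl lets C5 and C9 equilibrate afterwards to the trans ring fusion and the equatorial C9 substituent.

**C6=C7, 9 back to 6 through 8.** The enone is traced to saturated ketone 6 through its kinetic silyl enol ether 8. The forward steps must enolise toward C7 and not toward C9.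

**C1–C10 and C9–C11, 6 back to 2, 3 and 4.** Ketone 6 is cut at both bonds that leave ring B: C1–C10 to Grignard reagent 2 and enone 3, and C9–C11 to bromide 4 and the enolate 5 that the conjugate addition leaves behind. One operation thus gathers every carbon of ring A and the C11–C13/C16 stub, and sets C10, the one centre that cannot be corrected later, under catalyst control. C9 need not be controlled, since it is epimerisable.

**Reagents.** Grignard reagent 2 comes from bromide 1; stannane 14 comes from alcohol 11 and chloride 12.

## Alternatives that were turned down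

**Alternative 1: Diels–Alder construction of ring B first.**
- Disconnection: ring B is cut at C7–C8 and C9–C10 into 2,4-bis(trimethylsilyloxy)penta-1,3-diene A1 (C7, C6, C5, C10 and C20) and the fumarate-derived imide A2 (C8 with the C17 ester, C9 with C11 as the imide carbonyl).
- Forward key step: a chiral bis(oxazoline) complex of Cu(OTf)2 chelates the imide of A2, A1 adds, and loss of silanol on work-up gives enone A3.
- For: the cycloaddition is catalytic and enantioselective. The C6 oxygen and C17 are present at useful oxidation levels from the first step, so no oxygen transposition is needed. On this point the alternative is stronger than the chosen route.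
- Against: A3 contains no ring A carbon, and C10 is not yet quaternary. The chain would have to be added to the β,β-disubstituted enone of A3, with the C10 configuration relayed from C9 in a flexible monocycle instead of set by a catalyst. The C4–C5 bond would then still join a tertiary carbon to an enolate carbon, which is no easier than the cationic closure used here. The diene terminus that becomes C10 carries both a methyl and a silyloxy group, so one must point inward in the s-cis diene; this slows the cycloaddition and weakens facial control. The C8 stereocentre is made only to be erased, the C7=C8 unsaturation needs a separate dehydrogenation, and C11 must be reduced and extended by four carbons.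
- Comparison: the chosen route gives up the early C6 oxygen but brings in all of ring A and the side-chain stub in one flask and is clearly shorter.

**Alternative 2: Intramolecular Diels–Alder closing both rings.**
- Disconnection: C5–C10 and C8–C9 are cut together, leading to the acyclic siloxytriene A4.
- Forward key step: Lewis-acid activation of the (E)-3-methyl enal of A4 and cycloaddition onto the 2-silyloxydiene give the trans-fused adduct A5.
- For: one step forms both rings and four stereocentres and places oxygen on C6 and C17. It also avoids a cationic ring closure. In bond count per step it is stronger than the chosen route.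
- Against: the C5–C10 bond must join a diene terminus next to the gem-dimethyl carbon to the β,β-disubstituted carbon of the enal, which is a very congested transition state. A silyl enol ether facing a Lewis-acid-bound enal tends to react stepwise (Mukaiyama–Michael) or to lose silicon. Absolute control would need a chiral Lewis acid on a hindered, weakly binding enal. A4 needs a long linear synthesis with three defined alkene geometries. The C8 centre is again lost, and the C6 enol ether still has to be converted into the axial alcohol and the C7=C8 alkene.
- Comparison: the chosen route sets C10 by a catalytic reaction on a small commercial enone and then builds the remaining stereocentres one at a time under substrate control.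

**Alternative 3: Chiral-enamine Robinson annulation onto a preformed ring A.**
- Disconnection: ring B is cut at C9–C10 and C5–C6, leading to 2,2,6-trimethylcyclohexanone A6 and the alkylidene acetoacetate A8.
- Forward key step: A6 is converted into the secondary enamine A7 of an enantiopure 1-phenylethylamine, which adds through C10 to A8. Hydrolysis and aldol condensation of the acetyl methyl onto the C5 carbonyl give enone A9.
- For: ring A with its gem-dimethyl group is bought, so no cationic closure is needed, and C17 is present as an ester. On both points the alternative is stronger than the chosen route.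
- Against: the imine of the doubly flanked ketone A6 forms reluctantly, and a β-substituted acceptor reacts slowly with such enamines. The chiral amine is stoichiometric. A9 has its oxygen on C7 and not on C6, and C5 is sp2. The route therefore still needs removal of the C7 oxygen, introduction of the C6 oxygen trans to H-5 (a syn hydroboration of C5=C6 would give the wrong relation), creation of the ring-fusion centre, and two more side-chain carbons plus the diene.
- Comparison: in the chosen route the ring B carbonyl sits on C8, from where a single suprafacial shift takes the oxygen to C6 with the correct configuration, and the route needs fewer corrective steps.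

Key step: step 2

## Route

Remark: the enantiomer of the imidazolinium ligand precursor is the one that directs the alkyl group to the face of 3 that gives (S)-configured C10 in 5. It is written below as the L-leucinol-derived salt; if the sense of induction is the opposite, the D-leucinol-derived antipode is used in the same way.

Step 1
Reactants: 1 5-bromo-2-methylpent-2-ene
Product: 2 4-methylpent-3-enylmagnesium bromide
Conditions: Mg turnings, I2 (cat.), Et2O, reflux
Reagents that add atoms: magnesium, [Mg]
Why: Grignard formation by insertion of magnesium into the primary C–Br bond; the homoallylic bromide has no β-leaving group and the trisubstituted alkene is inert.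

Step 2
Reactants: 3 3-methylcyclohex-2-en-1-one; 2 4-methylpent-3-enylmagnesium bromide; 4 1-bromobut-2-yne
Product: 6 (2S,3S)-2-(but-2-yn-1-yl)-3-methyl-3-(4-methylpent-3-en-1-yl)cyclohexan-1-one (butynyl group cis to the methyl group), via bromomagnesium enolate 5 (not isolated)
Conditions: Cu(OTf)2 (3 mol %), (S)-1-(1-hydroxy-4-methylpentan-2-yl)-3-mesityl-4,5-dihydroimidazolium hexafluorophosphate (4 mol %), Et2O, 0 °C, slow addition of 2; then 4, DMPU, THF, 0 °C → rt
Reagents that add atoms: none
Why: The Grignard reagent deprotonates the imidazolinium salt and transmetalates to an alkoxide-tethered carbene–alkylcopper species, which binds the enone as a π-complex, adds oxidatively at C10 to a trivalent copper enolate and reductively eliminates, forming C1–C10 and leaving the C8–C9 bromomagnesium enolate 5 with its double bond fixed toward C9. The closest known reaction type is the copper–carbene-catalysed asymmetric conjugate addition of primary alkyl Grignard reagents to 3-methylcyclohex-2-enone with C-alkylation of the magnesium enolate by an activated halide in the same flask. No ring is closed. C10 is set by the ligand, which differentiates the two faces of the enone in the addition. C9 is set by the substrate: the bromide should approach the enolate face anti to the longer 4-methylpent-3-enyl chain on the neighbouring quaternary carbon, which places the butynyl group cis to the methyl group; the centre stays epimerisable next to the ketone, so any minor epimer converges in step 5. The step needs 1,4- over 1,2-addition (copper catalysis and slow addition of 2), alkylation at C9 and not C7 (the enolate is used as formed, and DMPU makes alkylation faster than proton transfer), SN2 over SN2′ displacement (the distal alkyne carbon carries a methyl group) and mono- over dialkylation (C9 becomes a hindered methine between a carbonyl and a quaternary carbon).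

Step 3
Reactants: 6 (2S,3S)-2-(but-2-yn-1-yl)-3-methyl-3-(4-methylpent-3-en-1-yl)cyclohexan-1-one
Product: 8 {[(5R,6S)-6-(but-2-yn-1-yl)-5-methyl-5-(4-methylpent-3-en-1-yl)cyclohex-1-en-1-yl]oxy}trimethylsilane, via lithium enolate 7 (not isolated)
Conditions: LiN(i-Pr)2, THF, −78 °C; then Me3SiCl, −78 °C → 0 °C
Reagents that add atoms: chlorotrimethylsilane, C[Si](C)(C)Cl
Why: Kinetic deprotonation by the hindered amide removes a proton from the C7 methylene and not from the C9 methine, which is shielded by the quaternary C10; O-silylation fixes the C7–C8 enolate, and C9 and C10 are untouched.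

Step 4
Reactants: 8 {[(5R,6S)-6-(but-2-yn-1-yl)-5-methyl-5-(4-methylpent-3-en-1-yl)cyclohex-1-en-1-yl]oxy}trimethylsilane
Product: 9 (5R,6S)-6-(but-2-yn-1-yl)-5-methyl-5-(4-methylpent-3-en-1-yl)cyclohex-2-en-1-one
Conditions: Pd(OAc)2 (1.05 equiv), MeCN, rt
Reagents that add atoms: none
Why: Saegusa–Ito oxidation: the silyl enol ether transmetalates to a divalent palladium enolate, and β-hydride elimination from C6 gives the C6=C7 enone; the internal alkyne and the trisubstituted alkene should be spectators at room temperature.

Step 5
Reactants: 9 (5R,6S)-6-(but-2-yn-1-yl)-5-methyl-5-(4-methylpent-3-en-1-yl)cyclohex-2-en-1-one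
Product: 10 (1S,4aR,8aR)-1-(but-2-yn-1-yl)-5,5,8a-trimethyl-4a,5,6,7,8,8a-hexahydronaphthalen-2(1H)-one (trans-fused; butynyl group equatorial and cis to the angular methyl group)
Conditions: TfOH (10 mol %), (CF3)2CHOH, 0 °C → rt; then NaOMe (0.2 equiv), MeOH, rt
Reagents that add atoms: none
Why: Proposed new method: Markovnikov protonation of the C3=C4 alkene gives the tertiary C4 cation, which should be captured through a six-membered chair transition state by C5 of the dienol tautomer (C8(OH)=C7–C6=C5) of the enone, re-forming the conjugated 6-en-8-one; the closest known reaction types are acid-mediated cation–olefin cyclisations terminated by the enol of a β-keto ester and the γ-selective SN1 alkylation of dienol derivatives; the methoxide stage equilibrates C5 (γ-position, through the dienolate) and C9 (α′-position), so that the trans ring fusion with axial C20 and the equatorial butynyl group cis to C20 should result.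

Step 6
Reactants: 11 (tributylstannyl)methanol; 12 1-(chloromethyl)-4-methoxybenzene
Product: 14 tributyl{[(4-methoxybenzyl)oxy]methyl}stannane, via sodium alkoxide 13 (not isolated)
Conditions: NaH, THF–DMF, 0 °C; then 12, Bu4NI (cat.), rt
Reagents that add atoms: none
Why: Williamson ether synthesis of the sodium alkoxide with a benzylic chloride under iodide catalysis; the C–Sn bond is stable to NaH.

Step 7
Reactants: 10 (1S,4aR,8aR)-1-(but-2-yn-1-yl)-5,5,8a-trimethyl-4a,5,6,7,8,8a-hexahydronaphthalen-2(1H)-one; 14 tributyl{[(4-methoxybenzyl)oxy]methyl}stannane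
Product: 16 (1S,2R,4aR,8aR)-1-(but-2-yn-1-yl)-2-{[(4-methoxybenzyl)oxy]methyl}-5,5,8a-trimethyl-1,2,4a,5,6,7,8,8a-octahydronaphthalen-2-ol (C8 hydroxyl on the face of C20), via organolithium reagent 15 (not isolated)
Conditions: 14, n-BuLi, THF, −78 °C; then 10, −78 °C; then H2O
Reagents that add atoms: none
Why: Tin–lithium exchange gives the α-alkoxy organolithium, which adds 1,2 to the enone carbonyl; it should enter on the face of C8 opposite the pseudo-axial C20 methyl on C10 (equatorial trajectory), so C17 becomes equatorial and the C8 hydroxyl axial, syn to C20.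

Step 8
Reactants: 16 (1S,2R,4aR,8aR)-1-(but-2-yn-1-yl)-2-{[(4-methoxybenzyl)oxy]methyl}-5,5,8a-trimethyl-1,2,4a,5,6,7,8,8a-octahydronaphthalen-2-ol
Product: 17 (1S,4S,4aS,8aR)-4-(but-2-yn-1-yl)-3-{[(4-methoxybenzyl)oxy]methyl}-4a,8,8-trimethyl-1,4,4a,5,6,7,8,8a-octahydronaphthalen-1-ol (C6 hydroxyl pseudo-axial, syn to C20)
Conditions: Ph3SiOReO3 (5 mol %), Et2O, −50 → 0 °C
Reagents that add atoms: none
Why: Perrhenate-catalysed 1,3-transposition of an allylic alcohol through a [3,3]-sigmatropic shift of the allyl perrhenate; within the ring the oxygen can only migrate suprafacially, so it should arrive at C6 on the face it occupied at C8, and the equilibrium should favour the secondary alcohol with the more substituted C7=C8 alkene.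

Step 9
Reactants: 17 (1S,4S,4aS,8aR)-4-(but-2-yn-1-yl)-3-{[(4-methoxybenzyl)oxy]methyl}-4a,8,8-trimethyl-1,4,4a,5,6,7,8,8a-octahydronaphthalen-1-ol
Product: 18 (1S,4S,4aS,8aR)-4-(but-2-yn-1-yl)-3-(hydroxymethyl)-4a,8,8-trimethyl-1,4,4a,5,6,7,8,8a-octahydronaphthalen-1-ol
Conditions: DDQ (1.2 equiv), CH2Cl2–pH 7 buffer, 0 °C
Reagents that add atoms: none
Why: Oxidative cleavage of the 4-methoxybenzyl ether by hydride abstraction and hydrolysis of the oxocarbenium ion; the alkyne, the ring alkene and the hindered secondary alcohol should survive buffered conditions at 0 °C.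

Step 10
Reactants: 18 (1S,4S,4aS,8aR)-4-(but-2-yn-1-yl)-3-(hydroxymethyl)-4a,8,8-trimethyl-1,4,4a,5,6,7,8,8a-octahydronaphthalen-1-ol; 19 bromoethene
Product: 21 (1S,4S,4aS,8aR)-3-(hydroxymethyl)-4a,8,8-trimethyl-4-[(2E)-3-methylpenta-2,4-dien-1-yl]-1,4,4a,5,6,7,8,8a-octahydronaphthalen-1-ol, via alkenylzirconocene 20 (not isolated)
Conditions: Cp2Zr(H)Cl (4 equiv), THF, rt → 45 °C; then ZnCl2 (1 equiv), Pd(PPh3)4 (5 mol %), 19 (3 equiv), THF, rt → 40 °C
Reagents that add atoms: none
Why: Hydrozirconation followed by Negishi coupling: Zr–H adds syn across the alkyne and, after equilibration with excess reagent, zirconium sits on the less hindered methyl-bearing C13; transmetalation to zinc and coupling under zerovalent palladium catalysis proceed with retention, which fixes the E geometry at C12=C13; the two hydroxyl groups are masked in the flask as zirconium alkoxides.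

Step 11
Reactants: 21 (1S,4S,4aS,8aR)-3-(hydroxymethyl)-4a,8,8-trimethyl-4-[(2E)-3-methylpenta-2,4-dien-1-yl]-1,4,4a,5,6,7,8,8a-octahydronaphthalen-1-ol
Product: 22 (1S,4S,4aR,8aS)-4-hydroxy-5,5,8a-trimethyl-1-[(2E)-3-methylpenta-2,4-dien-1-yl]-1,4,4a,5,6,7,8,8a-octahydronaphthalene-2-carbaldehyde
Conditions: TEMPO (10 mol %), PhI(OAc)2 (1.1 equiv), CH2Cl2, rt
Reagents that add atoms: none
Why: Oxoammonium-mediated oxidation is selective for the primary allylic alcohol over the hindered axial secondary alcohol at C6 and stops at the aldehyde; the diene is not attacked.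

Step 12
Reactants: 22 (1S,4S,4aR,8aS)-4-hydroxy-5,5,8a-trimethyl-1-[(2E)-3-methylpenta-2,4-dien-1-yl]-1,4,4a,5,6,7,8,8a-octahydronaphthalene-2-carbaldehyde
Product: 23 (1S,4S,4aS,8aR)-3-formyl-4a,8,8-trimethyl-4-[(2E)-3-methylpenta-2,4-dien-1-yl]-1,4,4a,5,6,7,8,8a-octahydronaphthalen-1-yl acetate
Conditions: Ac2O, DMAP, pyridine, CH2Cl2, rt → 40 °C
Reagents that add atoms: acetic anhydride, CC(=O)OC(C)=O
Why: DMAP-catalysed acylation of the hindered secondary alcohol with retention at C6; no centre in the molecule is epimerisable under these conditions.

Step 13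
Reactants: 23 (1S,4S,4aS,8aR)-3-formyl-4a,8,8-trimethyl-4-[(2E)-3-methylpenta-2,4-dien-1-yl]-1,4,4a,5,6,7,8,8a-octahydronaphthalen-1-yl acetate
Product: 24 (1S,4S,4aR,8aS)-4-acetoxy-5,5,8a-trimethyl-1-[(2E)-3-methylpenta-2,4-dien-1-yl]-1,4,4a,5,6,7,8,8a-octahydronaphthalene-2-carboxylic acid (the target, CNP0294871.1)
Conditions: NaClO2, NaH2PO4, 2-methylbut-2-ene (excess), t-BuOH–H2O, 0 °C → rt
Reagents that add atoms: sodium chlorite, [Na+].[O-]Cl=O
Why: Pinnick oxidation: chlorous acid adds to the aldehyde and fragments to the acid; the alkene scavenger removes hypochlorous acid before it can attack the diene, and the acetate and the C7=C8 alkene are untouched at pH 4.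

## Compound list

1 | 5-bromo-2-methylpent-2-ene | CC(C)=CCCBr | starting material
2 | 4-methylpent-3-enylmagnesium bromide | CC(C)=CCC[Mg]Br | intermediate
3 | 3-methylcyclohex-2-en-1-one | CC1=CC(=O)CCC1 | starting material
4 | 1-bromobut-2-yne | CC#CCBr | starting material
5 | bromomagnesium (S)-3-methyl-3-(4-methylpent-3-en-1-yl)cyclohex-1-en-1-olate | Br[Mg]OC1=C[C@](C)(CCC=C(C)C)CCC1 | intermediate
6 | (2S,3S)-2-(but-2-yn-1-yl)-3-methyl-3-(4-methylpent-3-en-1-yl)cyclohexan-1-one | CC#CC[C@@H]1C(=O)CCC[C@@]1(C)CCC=C(C)C | intermediate
7 | lithium (5R,6S)-6-(but-2-yn-1-yl)-5-methyl-5-(4-methylpent-3-en-1-yl)cyclohex-1-en-1-olate | CC#CC[C@@H]1C(O[Li])=CCC[C@@]1(C)CCC=C(C)C | intermediate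
8 | {[(5R,6S)-6-(but-2-yn-1-yl)-5-methyl-5-(4-methylpent-3-en-1-yl)cyclohex-1-en-1-yl]oxy}trimethylsilane | CC#CC[C@@H]1C(O[Si](C)(C)C)=CCC[C@@]1(C)CCC=C(C)C | intermediate
9 | (5R,6S)-6-(but-2-yn-1-yl)-5-methyl-5-(4-methylpent-3-en-1-yl)cyclohex-2-en-1-one | CC#CC[C@@H]1C(=O)C=CC[C@@]1(C)CCC=C(C)C | intermediate
10 | (1S,4aR,8aR)-1-(but-2-yn-1-yl)-5,5,8a-trimethyl-4a,5,6,7,8,8a-hexahydronaphthalen-2(1H)-one | CC#CC[C@@H]1C(=O)C=C[C@@H]2C(C)(C)CCC[C@@]12C | intermediate
11 | (tributylstannyl)methanol | CCCC[Sn](CCCC)(CCCC)CO | starting material
12 | 1-(chloromethyl)-4-methoxybenzene | COc1ccc(CCl)cc1 | starting material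
13 | sodium (tributylstannyl)methanolate | CCCC[Sn](CCCC)(CCCC)C[O-].[Na+] | intermediate
14 | tributyl{[(4-methoxybenzyl)oxy]methyl}stannane | CCCC[Sn](CCCC)(CCCC)COCc1ccc(OC)cc1 | intermediate
15 | {[(4-methoxybenzyl)oxy]methyl}lithium | [Li]COCc1ccc(OC)cc1 | intermediate
16 | (1S,2R,4aR,8aR)-1-(but-2-yn-1-yl)-2-{[(4-methoxybenzyl)oxy]methyl}-5,5,8a-trimethyl-1,2,4a,5,6,7,8,8a-octahydronaphthalen-2-ol | CC#CC[C@@H]1[C@@](O)(COCc3ccc(OC)cc3)C=C[C@@H]2C(C)(C)CCC[C@@]12C | intermediate
17 | (1S,4S,4aS,8aR)-4-(but-2-yn-1-yl)-3-{[(4-methoxybenzyl)oxy]methyl}-4a,8,8-trimethyl-1,4,4a,5,6,7,8,8a-octahydronaphthalen-1-ol | CC#CC[C@@H]1C(COCc3ccc(OC)cc3)=C[C@H](O)[C@@H]2C(C)(C)CCC[C@@]12C | intermediate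
18 | (1S,4S,4aS,8aR)-4-(but-2-yn-1-yl)-3-(hydroxymethyl)-4a,8,8-trimethyl-1,4,4a,5,6,7,8,8a-octahydronaphthalen-1-ol | CC#CC[C@@H]1C(CO)=C[C@H](O)[C@@H]2C(C)(C)CCC[C@@]12C | intermediate
19 | bromoethene (vinyl bromide) | C=CBr | starting material
20 | C13 alkenylchlorozirconocene of 18, (E)-configured, both hydroxyl groups as chlorozirconocene alkoxides | C/C(=C\C[C@@H]1C(CO[Zr](Cl)(C3C=CC=C3)C3C=CC=C3)=C[C@H](O[Zr](Cl)(C3C=CC=C3)C3C=CC=C3)[C@@H]2C(C)(C)CCC[C@@]12C)[Zr](Cl)(C1C=CC=C1)C1C=CC=C1 | intermediate
21 | (1S,4S,4aS,8aR)-3-(hydroxymethyl)-4a,8,8-trimethyl-4-[(2E)-3-methylpenta-2,4-dien-1-yl]-1,4,4a,5,6,7,8,8a-octahydronaphthalen-1-ol | C=C/C(C)=C/C[C@@H]1C(CO)=C[C@H](O)[C@@H]2C(C)(C)CCC[C@@]12C | intermediate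
22 | (1S,4S,4aR,8aS)-4-hydroxy-5,5,8a-trimethyl-1-[(2E)-3-methylpenta-2,4-dien-1-yl]-1,4,4a,5,6,7,8,8a-octahydronaphthalene-2-carbaldehyde | C=C/C(C)=C/C[C@@H]1C(C=O)=C[C@H](O)[C@@H]2C(C)(C)CCC[C@@]12C | intermediate
23 | (1S,4S,4aS,8aR)-3-formyl-4a,8,8-trimethyl-4-[(2E)-3-methylpenta-2,4-dien-1-yl]-1,4,4a,5,6,7,8,8a-octahydronaphthalen-1-yl acetate | C=C/C(C)=C/C[C@@H]1C(C=O)=C[C@H](OC(C)=O)[C@@H]2C(C)(C)CCC[C@@]12C | intermediate
24 | (1S,4S,4aR,8aS)-4-acetoxy-5,5,8a-trimethyl-1-[(2E)-3-methylpenta-2,4-dien-1-yl]-1,4,4a,5,6,7,8,8a-octahydronaphthalene-2-carboxylic acid | C=C/C(C)=C/C[C@@H]1C(C(=O)O)=C[C@H](OC(C)=O)[C@@H]2C(C)(C)CCC[C@@]12C | target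

## Step count and least certain steps

Total step count: 13. Longest linear sequence: 12 steps (steps 1–5 and 7–13, from 1 to 24); step 6 is a one-step side branch.

**Step 5 (proposed new method).**
- What may go wrong: the C3=C4 alkene may attack the acid-activated enone at C6 (a cationic conjugate addition giving a bridged bicycle) faster than the dienol forms and captures the C4 cation. The cation may also be lost by proton elimination or solvent capture without C–C bond formation. The ring fusion may settle cis if the thermodynamic preference for trans is smaller than assumed.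
- Fallback, known chemistry, from 9 back to 10: HCl (gas, CH2Cl2, −30 °C) adds across C3=C4 in the Markovnikov sense to give (5R,6S)-6-(but-2-yn-1-yl)-5-(4-chloro-4-methylpentyl)-5-methylcyclohex-2-en-1-one F1. Soft enolisation at the γ-carbon (t-BuMe2SiOTf, Et3N, CH2Cl2, 0 °C) gives the linear silyl dienol ether tert-butyl{[(5R,6S)-6-(but-2-yn-1-yl)-5-(4-chloro-4-methylpentyl)-5-methylcyclohexa-1,3-dien-1-yl]oxy}dimethylsilane F2. TiCl4 (CH2Cl2, −78 °C) then ionises the tertiary chloride, and the dienol ether is alkylated at C5 with loss of the silyl group as its chloride. This is the Lewis-acid-mediated SN1 tert-alkylation of silyl enol and dienol ethers, here intramolecular. The same methoxide equilibration then gives 10. In this variant ring B is a nucleophilic diene and no Brønsted acid or free enone is present when the cation forms, which removes the competing pathway.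

**Step 2 (key step).**
- What may go wrong: the bromomagnesium enolate next to the new quaternary carbon may alkylate slowly. Proton transfer between enolate and product would then scramble the regiochemistry and lead to alkylation at C7 or to double alkylation. Enantioselectivity may also be lower with this functionalised Grignard reagent than with simple alkyl reagents.
- Fallback, from 5 back to 6: the alkylation is taken out of the one-pot process. The enolate is quenched with Me3SiCl and Et3N and isolated as trimethyl{[(S)-3-methyl-3-(4-methylpent-3-en-1-yl)cyclohex-1-en-1-yl]oxy}silane F3, whose enantiomeric purity can be checked and, if need be, raised at this stage. MeLi (THF, 0 °C) then releases the salt-free lithium (S)-3-methyl-3-(4-methylpent-3-en-1-yl)cyclohex-1-en-1-olate F4, which is alkylated with 4 in THF–DMPU at −78 → 0 °C to give 6.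

**Step 8.**
- What may go wrong: the perrhenate ester may ionise to the allyl cation, with loss of stereochemical fidelity at C6 or elimination to a diene. The equilibrium may also not favour the doubly syn-axial C6 alcohol strongly enough.
- Fallback, from 16 back to 17: pyridinium chlorochromate, [C5H5NH][CrO3Cl] (CH2Cl2, rt), effects the Babler–Dauben oxidative transposition to (4S,4aS,8aR)-4-(but-2-yn-1-yl)-3-{[(4-methoxybenzyl)oxy]methyl}-4a,8,8-trimethyl-4a,5,6,7,8,8a-hexahydronaphthalen-1(4H)-one F5. Luche reduction (NaBH4, CeCl3·7H2O, MeOH, −40 °C) should then deliver hydride to C6 from the face opposite C20 and the axial C4 methyl, giving the axial alcohol 17. The C6 configuration is then set by the substrate and no longer relayed from C8.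

**Step 10.**
- What may go wrong: regiocontrol of the Zr–H addition may be incomplete, putting metal on C12. Transmetalation of the hindered internal alkenylzirconocene may be slow, leading to protodemetalation to the simple alkene.
- Fallback, from 18 back to 21: after the hydrozirconation the flask is treated with I2 (THF, 0 °C) to give (1S,4S,4aS,8aR)-3-(hydroxymethyl)-4-[(2E)-3-iodobut-2-en-1-yl]-4a,8,8-trimethyl-1,4,4a,5,6,7,8,8a-octahydronaphthalen-1-ol F6, which can be freed from its regioisomer by chromatography. Stille coupling with tributyl(vinyl)stannane (Pd2(dba)3, AsPh3, CuI, NMP, rt) then gives 21 with retention of geometry.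

## Further compounds

F1 | step 5 | (5R,6S)-6-(but-2-yn-1-yl)-5-(4-chloro-4-methylpentyl)-5-methylcyclohex-2-en-1-one | CC#CC[C@@H]1C(=O)C=CC[C@@]1(C)CCCC(C)(C)Cl
F2 | step 5 | tert-butyl{[(5R,6S)-6-(but-2-yn-1-yl)-5-(4-chloro-4-methylpentyl)-5-methylcyclohexa-1,3-dien-1-yl]oxy}dimethylsilane | CC#CC[C@@H]1C(O[Si](C)(C)C(C)(C)C)=CC=C[C@@]1(C)CCCC(C)(C)Cl
F3 | step 2 | trimethyl{[(S)-3-methyl-3-(4-methylpent-3-en-1-yl)cyclohex-1-en-1-yl]oxy}silane | C[Si](C)(C)OC1=C[C@](C)(CCC=C(C)C)CCC1
F4 | step 2 | lithium (S)-3-methyl-3-(4-methylpent-3-en-1-yl)cyclohex-1-en-1-olate | [Li]OC1=C[C@](C)(CCC=C(C)C)CCC1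
F5 | step 8 | (4S,4aS,8aR)-4-(but-2-yn-1-yl)-3-{[(4-methoxybenzyl)oxy]methyl}-4a,8,8-trimethyl-4a,5,6,7,8,8a-hexahydronaphthalen-1(4H)-one | CC#CC[C@@H]1C(COCc3ccc(OC)cc3)=CC(=O)[C@@H]2C(C)(C)CCC[C@@]12C
F6 | step 10 | (1S,4S,4aS,8aR)-3-(hydroxymethyl)-4-[(2E)-3-iodobut-2-en-1-yl]-4a,8,8-trimethyl-1,4,4a,5,6,7,8,8a-octahydronaphthalen-1-ol | C/C(I)=C\C[C@@H]1C(CO)=C[C@H](O)[C@@H]2C(C)(C)CCC[C@@]12C
A1 | alternative 1 | 2,4-bis(trimethylsilyloxy)penta-1,3-diene | C=C(O[Si](C)(C)C)C=C(C)O[Si](C)(C)C
A2 | alternative 1 | methyl (E)-4-oxo-4-(2-oxo-1,3-oxazolidin-3-yl)but-2-enoate | COC(=O)/C=C/C(=O)N1CCOC1=O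
A3 | alternative 1 | methyl trans-3-methyl-5-oxo-2-(2-oxooxazolidine-3-carbonyl)cyclohex-3-ene-1-carboxylate | O=C1OCCN1C(=O)[C@@H]1[C@@H](C(=O)OC)CC(=O)C=C1C
A4 | alternative 2 | (2E,8Z,10E)-12-[(tert-butyldimethylsilyl)oxy]-3,7,7-trimethyl-9-[(triisopropylsilyl)oxy]dodeca-2,8,10-trienal | O=C/C=C(\C)CCCC(C)(C)/C=C(O[Si](C(C)C)(C(C)C)C(C)C)/C=C/CO[Si](C)(C)C(C)(C)C
A5 | alternative 2 | trans-fused cycloadduct with C6 triisopropylsilyl enol ether, C9 formyl, C8 (tert-butyldimethylsilyloxy)methyl and C10 methyl | O=C[C@@H]1[C@H](CO[Si](C)(C)C(C)(C)C)C=C(O[Si](C(C)C)(C(C)C)C(C)C)[C@@H]2C(C)(C)CCC[C@@]12C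
A6 | alternative 3 | 2,2,6-trimethylcyclohexan-1-one | CC1CCCC(C)(C)C1=O
A7 | alternative 3 | 2,6,6-trimethyl-N-[(R)-1-phenylethyl]cyclohex-1-en-1-amine | CC1=C(N[C@H](C)c2ccccc2)C(C)(C)CCC1
A8 | alternative 3 | methyl 2-acetyl-5-[(tert-butyldimethylsilyl)oxy]pent-2-enoate (E/Z mixture) | COC(=O)C(C(C)=O)=CCCO[Si](C)(C)C(C)(C)C
A9 | alternative 3 | bicyclic 5-en-7-one with C8 methyl ester, C9 2-(tert-butyldimethylsilyloxy)ethyl arm and C10 methyl | CC(C)(C)[Si](C)(C)OCC[C@@H]1[C@@H](C(=O)OC)C(=O)C=C2C(C)(C)CCC[C@@]12C
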